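Compare the two simulated runs first.

| setting | Tuesday's | Monday's | flask |
|---|---|---|---|
| substrate | 16 mM | 23 mM | 31 mM |
| free catalyst | 1.5 mM (in portions, 2) | 1.5 mM (in portions, 2) | 1.5 mM (in portions, 2) |
| remark | run made earlier; portions every 3.0 s | run made earlier; portions every 3.0 s | the portions of free catalyst follow each other after 3.0 s, the first at the start |
| time |  |  | 8.0 min |

| run | time / min | substrate / % | product / % |
|---|---|---|---|
| Tuesday's | 0.500 | 14.0 | 82.3 |
| Tuesday's | 1.33 | 3.4 | 93.5 |
| Tuesday's | 2.50 | 2.1 | 94.7 |
| Tuesday's | 4.00 | 3.6 | 93.3 |
| Tuesday's | 6.00 | 2.6 | 93.5 |
| Tuesday's | 8.00 | 1.7 | 95.0 |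
| Tuesday's | 10.0 | 3.8 | 93.3 |
| Monday's | 0.500 | 19.2 | 81.6 |
| Monday's | 1.33 | 2.6 | 93.1 |
| Monday's | 2.50 | 3.7 | 95.8 |
| Monday's | 4.00 | 3.6 | 94.2 |
| Monday's | 6.00 | 2.4 | 94.9 |
| Monday's | 8.00 | 2.4 | 94.7 |
| Monday's | 10.0 | 2.1 | 93.5 |

(scatter of a reading: 1 percentage point)

- why nothing more happens at 8.0 min, or that something still does (it is still moving / all of the substrate has reacted / forward and back rates have come level / no working catalyst is left)
- how much of the substrate has reacted by 8.0 min
- how much product there is at 8.0 min, in percent of the substrate charged
- how much catalyst intermediate there is at 8.0 min, in percent of the substrate charged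

- the numbers in the tables scatter with a standard deviation of 1 percentage point
- what has gone from substrate into another species counts as reacted, even if it can come back
- the reaction counts as stopped when no species that holds the substrate changes by six tenths of a point or more over the second half of the time

Tuesday's flask and Monday's flask differ in substrate charge, 16 mM against 23 mM, with the same catalyst charge and dosing. Both read flat from 2.50 min on, so take the readings from there. Tuesday's flask reads [product]/[substrate] = 34.0 and Monday's flask 33.3, nearly the same, although their product at 8.00 min reads 15.2 mM and 21.8 mM. Call the mean of these readings, 33.7, the end ratio: [product]/[substrate] in a flat flask, the overall equilibrium constant. Its zero of the scale is a ratio of 1, with substrate and product equal. In these two flasks the ratio repeats while the amounts differ, so read both as ending with forward and back rates level.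

Substrate and product fall short of the charge. Read that gap as catalyst intermediate: 0.525 mM on Tuesday and 0.584 mM on Monday.

For the new flask, hold Monday's gap and share the rest by the end ratio. My reckoning gives catalyst intermediate 1.88%, substrate 2.83%, product 95.4% and conversion 97.2%, level by 8.0 min, which is later than the flat readings began.

The forecast says forward and back rates have come level, with conversion 97.1%, product 94.7% and catalyst intermediate 2.4%, on the ground that “A constant percentage, rather than a constant amount converted (15 vs 22 mM product), points to equilibrium, not catalyst death.”; its intermediate stands higher than mine and its product lower.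

The flask gives: forward and back rates have come level, conversion 97.1%, product 94.7%, catalyst intermediate 2.35%.

    substrate + free catalyst ⇌ catalyst intermediate (K = 2700 M⁻¹, k = 130 M⁻¹ s⁻¹)
    catalyst intermediate ⇌ free catalyst + product (K = 0.0120 M, k = 36.0 s⁻¹)
    free catalyst ⇌ dormant form (K = 1.60, k = 0.130 s⁻¹)

The slowest mode of this flask has a half-life of 0.291 min at 8.00 min, far shorter than the 8.0 min of the run, which makes 27.5 half-lives. Ten times the time leaves conversion at 97.1%. This flask holds catalyst intermediate 0.46 percentage points above my reckoning, and the end ratio 33.7 shares the rest to substrate 2.81%, against 2.92% in the flask. The neighbour flask charged with 6.0 mM of free catalyst holds 9.04% as catalyst intermediate, so the end ratio gives it substrate 2.62%, and it holds 2.72%.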